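A small charge of reagent, 0.240 M, faces starting material and partner that together could take 0.500 M, so reagent is the limiting reagent.

    starting material + reagent → open intermediate (k1 = 0.029 M⁻¹ min⁻¹)
    reagent + partner → second intermediate (k2 = 0.025 M⁻¹ min⁻¹)
    open intermediate + second intermediate → target (k3 = 0.032 M⁻¹ min⁻¹)
    2 open intermediate → homo product (k4 = 0.035 M⁻¹ min⁻¹)
    second intermediate + capture agent → trapped intermediate (k5 = 0.017 M⁻¹ min⁻¹)

the same everywhere: partner 0.300 M; reagent 0.240 M; capture agent 0.0200 M

| charge | starting material | time | remark |
|---|---|---|---|
| ash | 0.20 M (fed, over 1.00 h) | 2.0 h | all but starting material at the start; starting material goes in evenly over 1.00 h, the run ends at 2.0 h |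
| maple | 0.20 M |  | one stirred flow tank at steady state, fed with the mixture as stated, mean residence time 20.0 h |
| birch | 0.20 M | 2.0 h | everything together in a closed stirred flask, run for 2.0 h |
| larch | 0.20 M |  | a single well-mixed tank run continuously and read at steady state, 2.0 h in it on average |

- percentages count the starting material that a species holds: one homo product counts as two
- for a step with 2 of a species take k times the square, and two of it per event
- the stated concentrations are those of everything mixed, before any reaction; amounts are the same in each set-up
- the feed brings no volume worth counting
- run time (ash): 2.0 h

1. the set-up with the highest amount of open intermediate at the outlet or at the end, in percent of the starting material put in ("none" if the first two lie within 2 percentage points) (ash / maple / birch / larch / none)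
2. amount of open intermediate at the outlet or at the end, in percent of the starting material put in, ash
3. amount of open intermediate at the outlet or at the end, in percent of the starting material put in, maple
4. amount of open intermediate at the outlet or at the end, in percent of the starting material put in, birch
5. amount of open intermediate at the outlet or at the end, in percent of the starting material put in, larch

I turn the question round and ask what a long stay would need in order to pay. At charged concentrations starting material takes 43.6% of the reagent, and the reagent's mean life is 75.2 min. From these I reckon the supply of open intermediate, as a share of the starting material: 41.7% in birch, 32.2% in larch and 49.2% in maple, so maple is supplied more than larch.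

But supply has to survive the homo step. For the 2.0 h stay in larch, one over twice the homo constant and the stay gives 59.5% of the charge, and I call this the crossing level: the amount at which the homo step's first half-life equals the stay. Maple's stay brings it down to 5.95%. Larch's supply does lie below its own, but maple's stands 8.27 times above.

Dropping the coupling, each tank's supply equals its level times one plus level over crossing level. On my reckoned supplies that bounds larch at 23.2% and maple at 14.4%. To stand at that larch bound by the same relation, maple would need a supply of 113%, and I reckon less than that, 49.2%. In birch a portion stands about one reagent life, which gives a crossing level of 95.0% and a figure of 29.0%, above both tank bounds. My reckoning stops short of ash.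

The forecast names birch, with 20.5% for ash, 9% for maple, 24.5% for birch and 17.9% for larch. Its birch figure lies below mine. Its ground is that the closed flask “forms it fastest and has the least time to lose it”.

The simulation gives birch as best, with 21.1% for ash, 8.92% for maple, 24.8% for birch and 17.9% for larch. Larch stands below its crossing level of 59.5%, and at that amount the homo step's first half-life, 6.64 h, is longer than the 2.0 h stay. Maple stands above its crossing level of 5.95%, and there the same half-life, 13.3 h, is shorter than the 20.0 h stay.

The numbers were drawn at random within sensible limits, and the outcome is calculated.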